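## Retrosynthetic overview

1. Target 17 ← hydrogenolysis of dibenzyl flavonol 16 ← Algar–Flynn–Oyamada oxidative cyclisation of chalcone 14. Ring C is the only ring made and is formed last; rings A and B are bought as benzenes.
2. Chalcone 14 ← Claisen–Schmidt condensation of ring A ketone 12 with ring B aldehyde 6.
3. Aldehyde 6 ← B-alkyl Suzuki coupling of bromoaldehyde 4 with the 9-BBN adduct of (S)-2-methylbut-3-enyl benzoate 3.
4. Key step: 3 ← bromide 2 ← enantioselective copper-catalysed SN2′ methylation that desymmetrises (E)-1,4-dibromobut-2-ene 1 and sets the only stereocentre.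
5. Ketone 12 ← symmetric phloroacetophenone 7 (cheap bulk aromatic) by 4-O-benzylation, mono-O-methylation, Elbs para-hydroxylation and O-methylation.

Assumption: the stereocentre in the given SMILES is (S). (R,Rp)-Taniaphos is taken as the ligand enantiomer that gives the (S)-product in step 1; this sense of induction is not certain and is checked on the first run (chiral HPLC and optical rotation of 3), and (S,Sp)-Taniaphos is used if it proves opposite.

## Route

Step 1
Reactants: 1 (E)-1,4-dibromobut-2-ene
Product: 2 (S)-4-bromo-3-methylbut-1-ene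
Conditions: CuBr·SMe2 (2 mol%), (R,Rp)-Taniaphos (2.4 mol%), MeMgBr (1.15 equiv, 3 M in Et2O), CH2Cl2, −78 °C, slow addition of 1 over 2 h; MeOH quench; fractional distillation
Reagents that add atoms: methylmagnesium bromide, C[Mg]Br
Why: Copper-catalysed asymmetric allylic alkylation (anti-SN2′), in which the chiral monovalent copper–diphosphine methyl complex attacks one enantiotopic π-face of the symmetric dibromide (both termini are equivalent), creating the (S)-methyl stereocentre and the vinyl group in one C–C bond formation and stopping after one substitution because the remaining C–Br is an unactivated homoallylic bromide.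

Step 2
Reactants: 2 (S)-4-bromo-3-methylbut-1-ene
Product: 3 (S)-2-methylbut-3-en-1-yl benzoate
Conditions: PhCO2K (1.5 equiv), 18-crown-6 (5 mol%), DMF, 60 °C, 16 h
Reagents that add atoms: potassium benzoate, [K+].[O-]C(=O)c1ccccc1
Why: SN2 displacement of the primary bromide by a weakly basic carboxylate (which limits E2 to isoprene) leaves the stereocentre untouched and gives a non-volatile, UV-active ester on which the ee is measured and which is cleaved without a separate step in step 8.

Step 3
Reactants: 3 (S)-2-methylbut-3-en-1-yl benzoate; 4 4-(benzyloxy)-3-bromobenzaldehyde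
Product: 6 (2S)-4-[2-(benzyloxy)-5-formylphenyl]-2-methylbutyl benzoate, via B-alkyl-9-BBN borane 5 (not isolated)
Conditions: 3 (1.3 equiv), 9-BBN dimer (0.6 equiv), THF, 0 °C → rt, 4 h; then 4 (1.0 equiv), PdCl2(dppf)·CH2Cl2 (5 mol%), K3PO4 (3 equiv, 3 M aq), DMF, 60 °C, 12 h
Reagents that add atoms: none
Why: Anti-Markovnikov hydroboration followed by B-alkyl Suzuki–Miyaura coupling (zerovalent palladium formed in situ inserts into the aryl C–Br bond) joins the chain to ring B, with the alkene kept in excess over B–H so that no hydride remains to reduce the aldehyde and with the benzoate and the remote stereocentre unaffected.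

Step 4
Reactants: 7 1-(2,4,6-trihydroxyphenyl)ethanone (phloroacetophenone, dried)
Product: 8 1-[4-(benzyloxy)-2,6-dihydroxyphenyl]ethanone
Conditions: BnBr (1.0 equiv), K2CO3 (1.0 equiv), DMF, 0 °C → rt, 12 h
Reagents that add atoms: benzyl bromide, BrCc1ccccc1
Why: Williamson etherification occurs at the most acidic, non-chelated 4-OH (para to the acetyl), while the two hydrogen-bonded ortho-hydroxyls react much more slowly; di-O- and C-benzylated by-products are removed by chromatography.

Step 5
Reactants: 8 1-[4-(benzyloxy)-2,6-dihydroxyphenyl]ethanone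
Product: 9 1-[4-(benzyloxy)-2-hydroxy-6-methoxyphenyl]ethanone
Conditions: Me2SO4 (1.1 equiv), K2CO3 (1.5 equiv), acetone, reflux, 5 h
Reagents that add atoms: dimethyl sulfate, COS(=O)(=O)OC
Why: O-methylation of one of the two equivalent ortho-hydroxyls stops at the mono-ether because the remaining OH is then locked in a strong hydrogen bond to the ketone.

Step 6
Reactants: 9 1-[4-(benzyloxy)-2-hydroxy-6-methoxyphenyl]ethanone
Product: 11 1-[4-(benzyloxy)-3,6-dihydroxy-2-methoxyphenyl]ethanone, via potassium aryl sulfate 10 (not isolated)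
Conditions: K2S2O8 (1.2 equiv), 10% aq NaOH, pyridine, 15–20 °C, 24 h; acidify to pH 5 and extract unreacted 9 (recycled); then aqueous phase with 2 M HCl, Na2SO3 (cat.), 80 °C, 30 min
Reagents that add atoms: potassium peroxodisulfate, [K+].[K+].[O-]S(=O)(=O)OOS(=O)(=O)[O-]
Why: Elbs persulfate oxidation, in which the phenoxide attacks peroxodisulfate through its only free para position and acid hydrolysis of the aryl sulfate releases the hydroquinone, places the new oxygen unambiguously between OBn and OMe.

Step 7
Reactants: 11 1-[4-(benzyloxy)-3,6-dihydroxy-2-methoxyphenyl]ethanone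
Product: 12 1-[4-(benzyloxy)-6-hydroxy-2,3-dimethoxyphenyl]ethanone (4′-benzyloxy-2′-hydroxy-5′,6′-dimethoxyacetophenone)
Conditions: Me2SO4 (1.05 equiv), K2CO3 (1.2 equiv), acetone, reflux, N2, 4 h
Reagents that add atoms: dimethyl sulfate, COS(=O)(=O)OC
Why: Selective Williamson methylation of the free hydroquinone OH, since the other hydroxyl is chelated to the ketone and is inert to one equivalent of reagent under carbonate conditions.

Step 8
Reactants: 12 1-[4-(benzyloxy)-6-hydroxy-2,3-dimethoxyphenyl]ethanone; 6 (2S)-4-[2-(benzyloxy)-5-formylphenyl]-2-methylbutyl benzoate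
Product: 14 (E)-1-[4-(benzyloxy)-6-hydroxy-2,3-dimethoxyphenyl]-3-{4-(benzyloxy)-3-[(3S)-4-hydroxy-3-methylbutyl]phenyl}prop-2-en-1-one, via hydroxy aldehyde 13 (not isolated)
Conditions: 12 (1.0 equiv), 6 (1.1 equiv), KOH (50% aq, 10 equiv), EtOH, rt, 36 h; then 1 M HCl to pH 3
Reagents that add atoms: none
Why: Claisen–Schmidt aldol condensation gives the (E)-enone after E1cB dehydration while the excess KOH saponifies the benzoate in the same pot, and the alkyl stereocentre, not being alpha to any carbonyl, cannot epimerise.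

Step 9
Reactants: 14 the (E)-chalcone of step 8
Product: 16 7-(benzyloxy)-2-{4-(benzyloxy)-3-[(3S)-4-hydroxy-3-methylbutyl]phenyl}-3-hydroxy-5,6-dimethoxy-4H-chromen-4-one, via trans-dihydroflavonol 15 (not isolated)
Conditions: 30% H2O2 (6 equiv), 2 M aq NaOH (6 equiv), MeOH/THF (2:1), 0 °C → rt, 8 h; then 1 M HCl
Reagents that add atoms: hydrogen peroxide, OO
Why: Algar–Flynn–Oyamada reaction, in which alkaline peroxide oxidation of the 2′-hydroxychalcone closes ring C to the trans-dihydroflavonol that is dehydrogenated in situ to the flavonol, run cold because the 6′-methoxy group favours the competing aurone pathway.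

Step 10
Reactants: 16 the dibenzyl flavonol of step 9
Product: 17 3,7-dihydroxy-2-{4-hydroxy-3-[(3S)-4-hydroxy-3-methylbutyl]phenyl}-5,6-dimethoxy-4H-chromen-4-one (CNP0253239.1)
Conditions: H2 (1 atm), 10% Pd/C (palladium on carbon), THF/MeOH (1:1), rt, 3 h
Reagents that add atoms: none
Why: Hydrogenolysis of both benzyl aryl ethers over zerovalent palladium, under which the tetrasubstituted vinylogous-ester C2=C3 bond, the ketone and the stereocentre are not affected at 1 atm and room temperature.

## Compound list

1 | (E)-1,4-dibromobut-2-ene | BrC/C=C/CBr | starting material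
2 | (S)-4-bromo-3-methylbut-1-ene | C=C[C@H](C)CBr | intermediate
3 | (S)-2-methylbut-3-en-1-yl benzoate | C=C[C@H](C)COC(=O)c1ccccc1 | intermediate
4 | 4-(benzyloxy)-3-bromobenzaldehyde | O=Cc1ccc(OCc2ccccc2)c(Br)c1 | starting material
5 | (2S)-4-(9-borabicyclo[3.3.1]nonan-9-yl)-2-methylbutyl benzoate | B1(CC[C@H](C)COC(=O)c2ccccc2)C2CCCC1CCC2 | intermediate (not isolated)
6 | (2S)-4-[2-(benzyloxy)-5-formylphenyl]-2-methylbutyl benzoate | O=Cc1ccc(OCc2ccccc2)c(CC[C@H](C)COC(=O)c2ccccc2)c1 | intermediate
7 | 1-(2,4,6-trihydroxyphenyl)ethanone | CC(=O)c1c(O)cc(O)cc1O | starting material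
8 | 1-[4-(benzyloxy)-2,6-dihydroxyphenyl]ethanone | CC(=O)c1c(O)cc(OCc2ccccc2)cc1O | intermediate
9 | 1-[4-(benzyloxy)-2-hydroxy-6-methoxyphenyl]ethanone | CC(=O)c1c(O)cc(OCc2ccccc2)cc1OC | intermediate
10 | potassium 3-acetyl-6-(benzyloxy)-4-hydroxy-2-methoxyphenyl sulfate | CC(=O)c1c(O)cc(OCc2ccccc2)c(OS(=O)(=O)[O-])c1OC.[K+] | intermediate (not isolated)
11 | 1-[4-(benzyloxy)-3,6-dihydroxy-2-methoxyphenyl]ethanone | CC(=O)c1c(O)cc(OCc2ccccc2)c(O)c1OC | intermediate
12 | 1-[4-(benzyloxy)-6-hydroxy-2,3-dimethoxyphenyl]ethanone | CC(=O)c1c(O)cc(OCc2ccccc2)c(OC)c1OC | intermediate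
13 | 4-(benzyloxy)-3-[(3S)-4-hydroxy-3-methylbutyl]benzaldehyde | O=Cc1ccc(OCc2ccccc2)c(CC[C@H](C)CO)c1 | intermediate (not isolated)
14 | (E)-1-[4-(benzyloxy)-6-hydroxy-2,3-dimethoxyphenyl]-3-{4-(benzyloxy)-3-[(3S)-4-hydroxy-3-methylbutyl]phenyl}prop-2-en-1-one | COc1c(OC)c(OCc2ccccc2)cc(O)c1C(=O)/C=C/c1ccc(OCc2ccccc2)c(CC[C@H](C)CO)c1 | intermediate
15 | 2,3-trans-7-(benzyloxy)-2-{4-(benzyloxy)-3-[(3S)-4-hydroxy-3-methylbutyl]phenyl}-3-hydroxy-5,6-dimethoxychroman-4-one (both 2,3-trans ring diastereomers; ring centres left undefined) | COc1c(OCc5ccccc5)cc2OC(c3ccc(OCc4ccccc4)c(CC[C@H](C)CO)c3)C(O)C(=O)c2c1OC | intermediate (not isolated)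
16 | 7-(benzyloxy)-2-{4-(benzyloxy)-3-[(3S)-4-hydroxy-3-methylbutyl]phenyl}-3-hydroxy-5,6-dimethoxy-4H-chromen-4-one | COc1c(OCc5ccccc5)cc2oc(-c3ccc(OCc4ccccc4)c(CC[C@H](C)CO)c3)c(O)c(=O)c2c1OC | intermediate
17 | 3,7-dihydroxy-2-{4-hydroxy-3-[(3S)-4-hydroxy-3-methylbutyl]phenyl}-5,6-dimethoxy-4H-chromen-4-one | COc1c(O)cc2oc(-c3ccc(O)c(CC[C@H](C)CO)c3)c(O)c(=O)c2c1OC | target

## Step count and risks

Total step count: 10.
Longest linear sequence: 7 steps (7 → 8 → 9 → 11 → 12 → 14 → 16 → 17; steps 4–10). The side-chain branch (steps 1–3) joins at step 8.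

The three steps most likely to fail:

Step 1 (desymmetrising asymmetric SN2′ methylation). The risks are a lower ee or lower branched-to-linear ratio with MeMgBr on the dibromide than on oxygenated substrates, and loss of the volatile product 2. The ee cannot be upgraded later, so it must be at least about 95% at compound 3. The fallback sets out from 1. Mono-substitution with potassium benzoate (0.4 equiv relative to 1, DMF, rt; excess 1 recovered by distillation) gives (E)-4-bromobut-2-en-1-yl benzoate F1. This is a non-volatile, pre-differentiated allylic bromide of the substrate class for which the CuBr·SMe2/Taniaphos/MeMgBr alkylation (CH2Cl2, −78 °C) is best established. Its SN2′ methylation gives the benzoate directly, so the route is rejoined at 3 and compound 2 is bypassed. The stereocentre is then set on a substrate that no longer depends on desymmetrisation.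

Step 6 (Elbs oxidation). The expected conversion is low (typically 25–40% with recovered 9), and the hindered para position and the benzyl ether during acid hydrolysis add risk. The fallback sets out from 9. Teuber oxidation with potassium nitrosodisulfonate ON(SO3K)2 (2.2 equiv, KH2PO4 buffer, acetone/H2O, rt) dearomatises the phenol to 2-acetyl-5-(benzyloxy)-3-methoxycyclohexa-2,5-diene-1,4-dione F2. Reduction of this quinone with Na2S2O4 (EtOAc/H2O, rt) gives the hydroquinone, and the route is rejoined at 11.

Step 9 (Algar–Flynn–Oyamada reaction). The 6′-methoxy group can divert the oxidation to the aurone. The fallback sets out from 14. Oxidative cyclisation with I2 (10 mol%) in DMSO at 110 °C gives 7-(benzyloxy)-2-{4-(benzyloxy)-3-[(3S)-4-hydroxy-3-methylbutyl]phenyl}-5,6-dimethoxy-4H-chromen-4-one F3, a flavone in which ring C is closed with no aurone option. C3 is then hydroxylated by lithiation with LiN(i-Pr)2 (3 equiv, THF, −78 °C; the first equivalent is consumed by the alcohol), trapping with B(OMe)3 and oxidation with H2O2/AcOH. This gives the flavonol, and the route is rejoined at 16.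

## Further compounds

F1 | step 1 | (E)-4-bromobut-2-en-1-yl benzoate | BrC/C=C/COC(=O)c1ccccc1
F2 | step 6 | 2-acetyl-5-(benzyloxy)-3-methoxycyclohexa-2,5-diene-1,4-dione | CC(=O)C1=C(OC)C(=O)C(OCc2ccccc2)=CC1=O
F3 | step 9 | 7-(benzyloxy)-2-{4-(benzyloxy)-3-[(3S)-4-hydroxy-3-methylbutyl]phenyl}-5,6-dimethoxy-4H-chromen-4-one | COc1c(OCc5ccccc5)cc2oc(-c3ccc(OCc4ccccc4)c(CC[C@H](C)CO)c3)cc(=O)c2c1OC
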